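**Retrosynthetic overview**

1. The only ring, the 3,6-dihydro-1,2-dioxine, is formed last by suprafacial [4+2] addition of singlet oxygen across C3/C6 of an open-chain (3E,5Z)-3,5-dienoic acid; the diene geometry encodes the cis relation of CH2CO2H (C3) and ethyl (C6).
2. The diene is cut at C4–C5: Pd-catalysed alkenyl–alkenyl coupling of an (E)-4-iodohex-3-enoate with a (Z)-alkenylmetal made by syn-carbocupration of a C4 terminal alkyne with the side-chain alkylcopper.
3. Key C–C bond (C2–C3, acetate carbon to future ring carbon): an α-iodoacetate serves as an enolonium (a2) equivalent and adds through its α-carbon to the terminal carbon of the same C4 alkyne with anti iodine transfer. Two normally nucleophilic carbons are joined, and the C3=C4 geometry and the coupling handle are set in one step.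
4. Side chain: two zirconium-catalysed asymmetric carboaluminations (ethyl, then methyl) starting from a C6 1-alkene set both remote stereocentres.

Assumption: (+)-(NMI)2ZrCl2, i.e. (+)-bis(1-neomenthylindenyl)zirconium dichloride, gives the (S)-2-alkylalkylalane (mirror image of the (R)-selective (−)-complex); if the sense is the reverse, the (−)-complex is used and nothing else changes.

**Route**

Step 1
Reactants: 1 hex-1-ene; 2 triethylaluminium; 3 vinyl bromide
Product: 6 (4S)-4-ethyloct-1-ene, via alkyldiethylalane 4 (not isolated), via alkylzinc triflate 5 (not isolated)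
Conditions: 2 (1.5 equiv), (+)-(NMI)2ZrCl2 (5 mol%), CH2Cl2, 0 → 23 °C; evaporate; Zn(OTf)2 (1.5 equiv), DMF, 70 °C; 3 (6 equiv), PdCl2(DPEphos) (3 mol%), i-Bu2AlH (6 mol%), 23 °C
Reagents that add atoms: none
Why: Zirconium-catalysed asymmetric carboalumination (ZACA reaction) adds Et–Al across the terminal alkene with the chiral zirconocene choosing the alkene face, which sets the ethyl-bearing stereocentre as S (about 92% ee expected), and Al-to-Zn transmetalation followed by Negishi coupling with vinyl bromide forms the allyl C–C bond without touching that centre.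

Step 2
Reactants: 6 (4S)-4-ethyloct-1-ene; 7 trimethylaluminium
Product: 10 (2S,4S)-4-ethyl-2-methyloctan-1-ol, via alkyldimethylalane 8 (not isolated), via aluminium alkoxide 9 (not isolated)
Conditions: 7 (2.5 equiv), (+)-(NMI)2ZrCl2 (5 mol%), methylaluminoxane (MeAlO)n (1 equiv), CH2Cl2, 0 → 23 °C; O2 (1 atm), 0 → 23 °C; H2O work-up; SiO2 chromatography
Reagents that add atoms: dioxygen (O=O)
Why: A second ZACA reaction (methylalumination) sets the methyl-bearing stereocentre as S under catalyst control (about 6:1 over the 2R epimer expected), O2 oxidation of the C–Al bond gives the primary alcohol, and chromatography of the alcohol removes the minor diastereomers, which also purges the small amount of wrong C4 enantiomer from step 1 as a diastereomer.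

Step 3
Reactants: 10 (2S,4S)-4-ethyl-2-methyloctan-1-ol
Product: 11 (2S,4S)-1-bromo-4-ethyl-2-methyloctane
Conditions: CBr4 (1.2 equiv), PPh3 (1.25 equiv), CH2Cl2, 0 °C → rt
Reagents that add atoms: carbon tetrabromide (BrC(Br)(Br)Br)
Why: Appel reaction, an SN2 displacement of the alkoxyphosphonium ion by bromide at the primary carbon that leaves both stereocentres untouched.

Step 4 (key step)
Reactants: 12 but-1-yne; 13 methyl iodoacetate
Product: 14 methyl (3E)-4-iodohex-3-enoate
Conditions: 12 (3 equiv, condensed), Et3B (0.2 equiv), trace air, benzene, sealed vessel, 0 → 20 °C, dark; chromatography on AgNO3-impregnated SiO2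
Reagents that add atoms: none
Why: Iodine-atom-transfer radical addition (Kharasch-type ATRA, Et3B/O2 initiation) in which the iodoacetate acts as an enolonium (a2) equivalent: its α-carbon, normally the nucleophilic enolate carbon, is delivered as an electrophilic radical to the nucleophilic terminal carbon of the alkyne, and the bent vinyl radical then takes iodine anti to the new CH2CO2Me group to give mainly the E iodide (typically about 3–5:1, Z isomer removed), the geometry that later fixes C3 relative to C6.

Step 5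
Reactants: 11 (2S,4S)-1-bromo-4-ethyl-2-methyloctane; 12 but-1-yne; 14 methyl (3E)-4-iodohex-3-enoate
Product: 19 methyl (3E,5Z,8S,10S)-4,6,10-triethyl-8-methyltetradeca-3,5-dienoate, via alkylmagnesium bromide 15 (not isolated), via alkylcopper 16 (not isolated), via alkenylcopper 17 (not isolated), via alkenylzinc bromide 18 (not isolated)
Conditions: Mg, Et2O, 35 °C; CuBr·SMe2 (1 equiv), Et2O/Me2S, −45 °C; 12 (1.3 equiv), −25 °C, 3 h; ZnBr2 (1 equiv), THF, −20 °C; 14 (0.85 equiv), Pd(PPh3)4 (5 mol%), −10 → 20 °C
Reagents that add atoms: none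
Why: Normant syn-carbocupration puts the alkyl group on the internal alkyne carbon and copper cis to it on the terminal carbon, and Cu-to-Zn transmetalation followed by Pd-catalysed Negishi-type alkenyl–alkenyl coupling proceeds with retention at both sp2 carbons, so the 3E,5Z diene forms as one geometric isomer and no stereocentre is touched.

Step 6
Reactants: 19 methyl (3E,5Z,8S,10S)-4,6,10-triethyl-8-methyltetradeca-3,5-dienoate
Product: 21 (3E,5Z,8S,10S)-4,6,10-triethyl-8-methyltetradeca-3,5-dienoic acid, via lithium dienoate 20 (not isolated)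
Conditions: LiOH·H2O (3 equiv), THF/MeOH/H2O 3:1:1, 0 °C → rt; 1 M HCl to pH 3, 0 °C
Reagents that add atoms: lithium hydroxide ([Li+].[OH-])
Why: Saponification (BAc2 ester hydrolysis) at low temperature, where attack at the carbonyl is faster than α-deprotonation so the skipped 3,5-diene is not drawn into conjugation and no stereocentre is involved.

Step 7
Reactants: 21 (3E,5Z,8S,10S)-4,6,10-triethyl-8-methyltetradeca-3,5-dienoic acid
Product: 22 2-[(3R,6R)-4,6-diethyl-6-[(2S,4S)-4-ethyl-2-methyloctyl]-3,6-dihydro-1,2-dioxin-3-yl]acetic acid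
Conditions: O2 (1 atm), tetraphenylporphyrin (1 mol%), CH2Cl2, −20 °C, white LED; preparative HPLC
Reagents that add atoms: dioxygen (O=O)
Why: Photosensitised [4+2] cycloaddition of singlet oxygen to the s-cis diene (favoured by the C4 ethyl group) is suprafacial, so the two outside groups (CH2CO2H on C3, ethyl on C6) end up cis and C3 and C6 are set together in the 3R,6R/3S,6S relative sense, while the remote side-chain centres do not differentiate the two diene faces, so 22 and its 3S,6S diastereomer form in about equal amounts and 22 is isolated by preparative HPLC.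

**Compound list**

1 | hex-1-ene | C=CCCCC | starting material
2 | triethylaluminium | CC[Al](CC)CC | starting material
3 | vinyl bromide | C=CBr | starting material
4 | diethyl[(2S)-2-ethylhexyl]alane | CCCC[C@H](CC)C[Al](CC)CC | intermediate
5 | [(2S)-2-ethylhexyl]zinc triflate | CCCC[C@H](CC)C[Zn]OS(=O)(=O)C(F)(F)F | intermediate
6 | (4S)-4-ethyloct-1-ene | CCCC[C@H](CC)CC=C | intermediate
7 | trimethylaluminium | C[Al](C)C | starting material
8 | [(2S,4S)-4-ethyl-2-methyloctyl]dimethylalane | CCCC[C@H](CC)C[C@H](C)C[Al](C)C | intermediate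
9 | dimethoxy[(2S,4S)-4-ethyl-2-methyloctyloxy]alane | CCCC[C@H](CC)C[C@H](C)CO[Al](OC)OC | intermediate
10 | (2S,4S)-4-ethyl-2-methyloctan-1-ol | CCCC[C@H](CC)C[C@H](C)CO | intermediate
11 | (2S,4S)-1-bromo-4-ethyl-2-methyloctane | CCCC[C@H](CC)C[C@H](C)CBr | intermediate
12 | but-1-yne | CCC#C | starting material
13 | methyl iodoacetate | COC(=O)CI | starting material
14 | methyl (3E)-4-iodohex-3-enoate | CC/C(I)=C\CC(=O)OC | intermediate
15 | [(2S,4S)-4-ethyl-2-methyloctyl]magnesium bromide | CCCC[C@H](CC)C[C@H](C)C[Mg]Br | intermediate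
16 | [(2S,4S)-4-ethyl-2-methyloctyl]copper | CCCC[C@H](CC)C[C@H](C)C[Cu] | intermediate
17 | [(1Z,4S,6S)-2,6-diethyl-4-methyldec-1-en-1-yl]copper | CCCC[C@H](CC)C[C@H](C)C/C(CC)=C\[Cu] | intermediate
18 | [(1Z,4S,6S)-2,6-diethyl-4-methyldec-1-en-1-yl]zinc bromide | CCCC[C@H](CC)C[C@H](C)C/C(CC)=C\[Zn]Br | intermediate
19 | methyl (3E,5Z,8S,10S)-4,6,10-triethyl-8-methyltetradeca-3,5-dienoate | CCCC[C@H](CC)C[C@H](C)C/C(CC)=C\C(CC)=C\CC(=O)OC | intermediate
20 | lithium (3E,5Z,8S,10S)-4,6,10-triethyl-8-methyltetradeca-3,5-dienoate | CCCC[C@H](CC)C[C@H](C)C/C(CC)=C\C(CC)=C\CC(=O)[O-].[Li+] | intermediate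
21 | (3E,5Z,8S,10S)-4,6,10-triethyl-8-methyltetradeca-3,5-dienoic acid | CCCC[C@H](CC)C[C@H](C)C/C(CC)=C\C(CC)=C\CC(=O)O | intermediate
22 | 2-[(3R,6R)-4,6-diethyl-6-[(2S,4S)-4-ethyl-2-methyloctyl]-3,6-dihydro-1,2-dioxin-3-yl]acetic acid | CCCC[C@H](CC)C[C@H](C)C[C@]1(CC)C=C(CC)[C@@H](CC(=O)O)OO1 | target

**Step count and risks**

Total step count: 7. Longest linear sequence: 6 steps (steps 1, 2, 3, 5, 6, 7, from hex-1-ene); step 4 is a one-step branch.

Most likely to fail, first: step 7. Ene hydroperoxides compete with the [4+2] mode, and the two diene faces are not differentiated, so half of the cycloadduct is the 3S,6S isomer and the separation of two acids rests on HPLC. The fallback sets out from ester 19 and comes back at 22. Ester 19 is reduced with i-Bu2AlH (CH2Cl2, −78 → 0 °C) to (3E,5Z,8S,10S)-4,6,10-triethyl-8-methyltetradeca-3,5-dien-1-ol F1. Photooxygenation of this neutral dienol (O2, tetraphenylporphyrin, CH2Cl2, −20 °C) gives 2-[(3R,6R)-4,6-diethyl-6-[(2S,4S)-4-ethyl-2-methyloctyl]-3,6-dihydro-1,2-dioxin-3-yl]ethan-1-ol F2 together with its 3S,6S isomer, which are separated on silica as alcohols or as esters of a chiral acid. The alcohol is then oxidised to 22 with TEMPO/PhI(OAc)2 in MeCN–H2O, conditions that are neither basic nor reducing toward the O–O bond. The carboxyl group is thus unveiled by oxidation after ring formation instead of by hydrolysis before it.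

Second: step 4. The E:Z ratio of the iodine transfer may be lower than hoped and the isomers may be hard to separate; a Z contaminant would give a (3Z)-diene that cannot reach the s-cis form and is lost in step 7. The fallback sets out from bromide 11 and comes back at ester 19. Alkenylcopper 17, made from 11 as in step 5, is added syn to methyl pent-2-ynoate (Et2O/THF, Me3SiCl, −78 °C) to give methyl (2E,4Z,7S,9S)-3,5,9-triethyl-7-methyltrideca-2,4-dienoate F3, in which both trisubstituted double bonds are fixed by syn-carbocupration. Saponification with LiOH gives lithium (2E,4Z,7S,9S)-3,5,9-triethyl-7-methyltrideca-2,4-dienoate F4 and, after acidification, (2E,4Z,7S,9S)-3,5,9-triethyl-7-methyltrideca-2,4-dienoic acid F5. Oxalyl chloride converts it into (2E,4Z,7S,9S)-3,5,9-triethyl-7-methyltrideca-2,4-dienoyl chloride F6, and CH2N2 then gives (3E,5Z,8S,10S)-1-diazo-4,6,10-triethyl-8-methyltetradeca-3,5-dien-2-one F7. Wolff rearrangement (PhCO2Ag, Et3N, MeOH) moves the intact dienyl group onto the new CH2 and delivers 19.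

Third: step 5. It relays four organometallics in one pot; the β-branched alkylcopper may add sluggishly to the volatile alkyne or metalate it, and leftover alkylcopper can couple with 14. The fallback sets out from iodide 14 (with bromide 11 as the second partner) and comes back at ester 19. Iodide 14 is formylated (CO, Bu3SnH, Pd(PPh3)4, THF, 50 °C) to methyl (3E)-4-ethyl-5-oxopent-3-enoate F8. Ramirez olefination (CBr4, PPh3, CH2Cl2, 0 °C) gives methyl (3E)-6,6-dibromo-4-ethylhexa-3,5-dienoate F9. Trans-selective Negishi monoethylation (Et2Zn, PdCl2(DPEphos), THF, 0 °C) replaces the bromine trans to the dienyl chain and gives methyl (3E,5Z)-6-bromo-4-ethylocta-3,5-dienoate F10. Bromide 11 is converted through 15 and ZnBr2 into [(2S,4S)-4-ethyl-2-methyloctyl]zinc bromide F11, which replaces the remaining bromine with retention under Pd(t-Bu3P)2 catalysis and gives 19. The C5=C6 geometry then comes from two stereoselective cross-couplings on a 1,1-dibromoalkene instead of an alkyne carbometalation.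

**Further compounds**

F1 | step 7 | (3E,5Z,8S,10S)-4,6,10-triethyl-8-methyltetradeca-3,5-dien-1-ol | CCCC[C@H](CC)C[C@H](C)C/C(CC)=C\C(CC)=C\CCO
F2 | step 7 | 2-[(3R,6R)-4,6-diethyl-6-[(2S,4S)-4-ethyl-2-methyloctyl]-3,6-dihydro-1,2-dioxin-3-yl]ethan-1-ol | CCCC[C@H](CC)C[C@H](C)C[C@]1(CC)C=C(CC)[C@@H](CCO)OO1
F3 | step 4 | methyl (2E,4Z,7S,9S)-3,5,9-triethyl-7-methyltrideca-2,4-dienoate | CCCC[C@H](CC)C[C@H](C)C/C(CC)=C\C(CC)=C\C(=O)OC
F4 | step 4 | lithium (2E,4Z,7S,9S)-3,5,9-triethyl-7-methyltrideca-2,4-dienoate | CCCC[C@H](CC)C[C@H](C)C/C(CC)=C\C(CC)=C\C(=O)[O-].[Li+]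
F5 | step 4 | (2E,4Z,7S,9S)-3,5,9-triethyl-7-methyltrideca-2,4-dienoic acid | CCCC[C@H](CC)C[C@H](C)C/C(CC)=C\C(CC)=C\C(=O)O
F6 | step 4 | (2E,4Z,7S,9S)-3,5,9-triethyl-7-methyltrideca-2,4-dienoyl chloride | CCCC[C@H](CC)C[C@H](C)C/C(CC)=C\C(CC)=C\C(=O)Cl
F7 | step 4 | (3E,5Z,8S,10S)-1-diazo-4,6,10-triethyl-8-methyltetradeca-3,5-dien-2-one | CCCC[C@H](CC)C[C@H](C)C/C(CC)=C\C(CC)=C\C(=O)C=[N+]=[N-]
F8 | step 5 | methyl (3E)-4-ethyl-5-oxopent-3-enoate | CC/C(C=O)=C\CC(=O)OC
F9 | step 5 | methyl (3E)-6,6-dibromo-4-ethylhexa-3,5-dienoate | CC/C(C=C(Br)Br)=C\CC(=O)OC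
F10 | step 5 | methyl (3E,5Z)-6-bromo-4-ethylocta-3,5-dienoate | Br/C(CC)=C\C(CC)=C\CC(=O)OC
F11 | step 5 | [(2S,4S)-4-ethyl-2-methyloctyl]zinc bromide | CCCC[C@H](CC)C[C@H](C)C[Zn]Br
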